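**Strategy.** The hydroazulene is disconnected at C1–C5 and C9–C10 (daucane numbering) by an intramolecular de Mayo sequence. In the seven-membered ring, C6 and C9 are 1,5-related through C5, C1 and C10, and C1–C5 is the bond shared with the five-membered ring. A cyclopentane-1,3-dione enol acetate (C5=C9) with a tethered C1=C10 alkene therefore gives both rings. The [2+2] photocycloaddition closes the cyclopentane; acetate methanolysis then opens the cyclobutanol by retro-aldol cleavage of C5–C9, expanding the dione ring to the cycloheptane and setting C1 and C5. The precursor is a 3-acetoxy-2-substituted cyclopent-2-enone whose free (R)-tertiary carbinol hydrogen-bonds to the enone carbonyl.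

Key step: step 13

Remark: bicyclic compounds carry daucane numbering (C1 ring-fusion CMe, C2–C3 CH2, C4 isopropyl carbinol, C5 ring-fusion CH, C6–C10 the other seven-ring atoms) and β is the face of the C1 methyl; iodide 4 and acid chloride 29 are assumed to be purchasable.

Step 1
Reactants: 1 (R)-2-hydroxy-3-methylbutanoic acid; 2 pivalaldehyde
Product: 3 (2R,5R)-2-tert-butyl-5-isopropyl-1,3-dioxolan-4-one (2,5-cis)
Conditions: TsOH·H2O (cat.), H2SO4 (cat.), pentane, reflux, water separator; crystallisation of the cis isomer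
Reagents that add atoms: none
Why: Acid-catalysed acetalisation under thermodynamic control should give mainly the cis dioxolanone, whose new acetal centre (2R) is set by the existing centre and stores its configuration for the next step (self-regeneration of stereocentres).

Step 2
Reactants: 3 (2R,5R)-2-tert-butyl-5-isopropyl-1,3-dioxolan-4-one; 4 4-iodo-2-methylbut-1-ene
Product: 5 (2R,5R)-2-tert-butyl-5-isopropyl-5-(3-methylbut-3-en-1-yl)-1,3-dioxolan-4-one
Conditions: LiN(iPr)2, THF, −78 °C; then 4, DMPU, −78 → −20 °C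
Reagents that add atoms: none
Why: SN2 alkylation of the lithium enolate on the face anti to the tert-butyl group should put the chain where the hydrogen was (overall retention) and fix the quaternary carbinol carbon (future C4) as R, the iodide and DMPU favouring substitution over elimination.

Step 3
Reactants: 5 (2R,5R)-2-tert-butyl-5-isopropyl-5-(3-methylbut-3-en-1-yl)-1,3-dioxolan-4-one
Product: 6 (R)-2-isopropyl-5-methylhex-5-ene-1,2-diol
Conditions: LiAlH4, THF, 0 °C → rt
Reagents that add atoms: none
Why: Hydride reduction of the lactone acetal should release the 1,2-diol (the acetal carbon leaves as neopentyl alcohol) without touching the quaternary centre.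

Step 4
Reactants: 6 (R)-2-isopropyl-5-methylhex-5-ene-1,2-diol
Product: 7 (R)-2-isopropyl-5-methyl-1,2-bis(triethylsilyloxy)hex-5-ene
Conditions: TESOTf, 2,6-lutidine, CH2Cl2, −78 → 0 °C
Reagents that add atoms: triethylsilyl trifluoromethanesulfonate, CC[Si](CC)(CC)OS(=O)(=O)C(F)(F)F
Why: The silyl triflate should silylate the primary and the hindered tertiary hydroxyl alike.

Step 5
Reactants: 7 (R)-2-isopropyl-5-methyl-1,2-bis(triethylsilyloxy)hex-5-ene
Product: 8 (R)-2-isopropyl-5-methyl-2-(triethylsilyloxy)hex-5-enal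
Conditions: (COCl)2, DMSO, CH2Cl2, −78 → −40 °C; Et3N, −78 °C → rt
Reagents that add atoms: none
Why: Under Swern conditions a primary triethylsilyl ether is cleaved and oxidised in one operation while the tertiary silyl ether stays, and the aldehyde has no α-hydrogen to epimerise.

Step 6
Reactants: 8 (R)-2-isopropyl-5-methyl-2-(triethylsilyloxy)hex-5-enal
Product: 9 (R)-3-isopropyl-6-methyl-3-(triethylsilyloxy)hept-6-en-1-yne
Conditions: dimethyl (1-diazo-2-oxopropyl)phosphonate, K2CO3, MeOH, 0 °C → rt
Reagents that add atoms: dimethyl (1-diazo-2-oxopropyl)phosphonate, CC(=O)C(=[N+]=[N-])P(=O)(OC)OC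
Why: The Ohira–Bestmann variant of the Seyferth–Gilbert homologation should convert the non-enolisable aldehyde into the terminal alkyne under mild base that leaves the silyl ether and the alkene alone.

Step 7
Reactants: 9 (R)-3-isopropyl-6-methyl-3-(triethylsilyloxy)hept-6-en-1-yne; 10 3-bromo-1,1-dimethoxypropane
Product: 11 (R)-6-isopropyl-1,1-dimethoxy-9-methyl-6-(triethylsilyloxy)dec-9-en-4-yne
Conditions: n-BuLi, THF, −78 °C; then 10, DMPU, −78 °C → rt
Reagents that add atoms: none
Why: SN2 alkylation of the lithium acetylide with the primary bromide should attach the three-carbon acetal arm at the unhindered alkyne terminus.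

Step 8
Reactants: 11 (R)-6-isopropyl-1,1-dimethoxy-9-methyl-6-(triethylsilyloxy)dec-9-en-4-yne
Product: 12 (R)-6-isopropyl-9-methyl-6-(triethylsilyloxy)dec-9-en-4-ynal
Conditions: PPTS (cat.), acetone/H2O, 45 °C
Reagents that add atoms: water, O
Why: Mild acid hydrolysis of the dimethyl acetal should free the aldehyde while the hindered tertiary silyl ether and the 1,1-disubstituted alkene survive.

Step 9
Reactants: 12 (R)-6-isopropyl-9-methyl-6-(triethylsilyloxy)dec-9-en-4-ynal
Product: 13 2-[(R)-2,6-dimethyl-3-(triethylsilyloxy)hept-6-en-3-yl]cyclopent-2-en-1-one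
Conditions: [Rh(dppe)]2(BF4)2 (cat.), acetone, rt
Reagents that add atoms: none
Why: Cationic monovalent rhodium should insert into the aldehyde C–H bond and add acyl and hydride trans across the alkyne in the endo mode (known intramolecular hydroacylation of 4-alkynals), closing the cyclopentenone with the carbinol substituent on the α-carbon without any cationic or radical centre next to the tethered alkene.

Step 10
Reactants: 13 2-[(R)-2,6-dimethyl-3-(triethylsilyloxy)hept-6-en-3-yl]cyclopent-2-en-1-one
Product: 15 3-hydroxy-2-[(R)-2,6-dimethyl-3-(triethylsilyloxy)hept-6-en-3-yl]cyclopentan-1-one, via β-boryl ketone 14 (not isolated)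
Conditions: B2pin2, CuCl (cat.), NaOtBu (cat.), DPEphos (cat.), MeOH, THF, rt; then NaBO3·4H2O, THF/H2O, rt
Reagents that add atoms: bis(pinacolato)diboron, CC1(C)OB(OC1(C)C)B1OC(C)(C)C(C)(C)O1; sodium perborate, [Na+].[O-]OB=O
Why: Copper-catalysed conjugate borylation should place boron on the unsubstituted β-carbon (the isolated alkene is inert) and perborate oxidation turns C–B into C–OH, the two new ring centres being removed in the next step.

Step 11
Reactants: 15 3-hydroxy-2-[(R)-2,6-dimethyl-3-(triethylsilyloxy)hept-6-en-3-yl]cyclopentan-1-one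
Product: 17 2-[(R)-2,6-dimethyl-3-(triethylsilyloxy)hept-6-en-3-yl]-3-oxocyclopent-1-en-1-yl acetate, via silyloxy dione 16 (not isolated)
Conditions: Dess–Martin periodinane, CH2Cl2, rt; then Ac2O, pyridine, DMAP (cat.), 0 °C
Reagents that add atoms: acetic anhydride, CC(=O)OC(C)=O
Why: Dess–Martin oxidation should give the enolised 2-substituted cyclopentane-1,3-dione, whose two oxygens are equivalent, so O-acetylation can give only one enol acetate.

Step 12
Reactants: 17 2-[(R)-2,6-dimethyl-3-(triethylsilyloxy)hept-6-en-3-yl]-3-oxocyclopent-1-en-1-yl acetate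
Product: 18 2-[(R)-3-hydroxy-2,6-dimethylhept-6-en-3-yl]-3-oxocyclopent-1-en-1-yl acetate
Conditions: HF·pyridine, THF, 0 °C
Reagents that add atoms: none
Why: Fluoride-mediated desilylation under weakly acidic conditions should free the tertiary hydroxyl (needed as hydrogen-bond donor in step 13 and as directing group in step 14) and leave the enol acetate intact.

Step 13
Reactants: 18 2-[(R)-3-hydroxy-2,6-dimethylhept-6-en-3-yl]-3-oxocyclopent-1-en-1-yl acetate
Product: 20 trans-fused 4β-hydroxy-4α-isopropyl-1β-methylhydroazulene-6,9-dione (5α-H), via cyclobutane photoadduct 19 (not isolated)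
Conditions: hν (350 nm, Pyrex), degassed hexane/CH2Cl2, high dilution, 0 °C; then K2CO3 (cat.), MeOH, 0 °C
Reagents that add atoms: none
Why: The triplet β-acetoxy enone should add to the tethered alkene stepwise, forming C5–C1 first (1,4-diradical) and then C9–C10; methoxide then removes the acetate and the strained cyclobutanolate cleaves C5–C9 by retro-aldol reaction, which is the intramolecular de Mayo reaction known for enol esters of 2-alkenylcyclopentane-1,3-diones. The cyclopentane closes by 1,5-closure of the 1,6-diene (rule of five, exo at C1), the cyclobutane by collapse of the C9/C10 diradical, and the cycloheptane arises by ring expansion when the bond shared by the four- and five-membered rings breaks. C1 is set in the first bond formation: in the non-polar medium the O–H···O=C6 hydrogen bond holds the C4–O bond in the enone plane on the C6 side, so C3 delivers the alkene to one face of C5 while isopropyl lies on the other, which puts C10 cis to isopropyl and the C1 methyl cis to the hydroxyl as in the target (hydrogen-bond-directed enone–alkene photocycloadditions are known). C5 is set by protonation of the enolate and should equilibrate under K2CO3 to the trans-fused ketone, in which C6 is anti to isopropyl and keeps the hydrogen bond to the C4 hydroxyl. The step needs straight and not crossed addition (secured by the three-atom tether), one enone face (secured by the hydrogen bond), and fragmentation of the cyclobutanol only (its strain sets it apart from the unstrained tertiary aldol of the five-membered ring at 0 °C).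

Step 14
Reactants: 20 trans-fused 4β-hydroxy-4α-isopropyl-1β-methylhydroazulene-6,9-dione
Product: 21 4β,6α-dihydroxy-4α-isopropyl-1β-methyl-5α-H-hydroazulen-9-one
Conditions: Me4NBH(OAc)3, MeCN/AcOH, −25 °C
Reagents that add atoms: none
Why: In the Evans–Saksena reduction the borohydride binds the 4β-hydroxyl and delivers hydride intramolecularly to the β face of C6, which should give the 6α (1,3-anti) alcohol and leave the remote, undirected C9 ketone untouched.

Step 15
Reactants: 21 4β,6α-dihydroxy-4α-isopropyl-1β-methyl-5α-H-hydroazulen-9-one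
Product: 22 4β,6α-O-isopropylidene acetal of 21
Conditions: 2,2-dimethoxypropane, PPTS (cat.), CH2Cl2, rt
Reagents that add atoms: 2,2-dimethoxypropane, COC(C)(C)OC
Why: Transacetalisation should tie the 1,3-diol into a six-membered acetonide (the equatorial C4 and C6–O bonds on C5–C6 are gauche), masking both hydroxyls for the base and oxidant steps.

Step 16
Reactants: 22 4β,6α-O-isopropylidene acetal of 21
Product: 23 8-methyl derivative of 22 (C8 epimers)
Conditions: LiN(iPr)2, THF, −78 °C; then MeI, −78 → −30 °C
Reagents that add atoms: iodomethane, CI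
Why: Kinetic deprotonation should occur at C8 and not at C10, which is flanked by the quaternary C1, and C-methylation introduces the C8 methyl; the C8 configuration is irrelevant because C8 becomes sp2 in the next step.

Step 17
Reactants: 23 8-methyl derivative of 22
Product: 24 4β,6α-O-isopropylidene-4α-isopropyl-1β,8-dimethyl-5α-H-hydroazul-7-en-9-one
Conditions: IBX, DMSO, 70 °C
Reagents that add atoms: none
Why: IBX dehydrogenation through the more substituted enol should give the conjugated endocyclic C7=C8 enone, the C10 side being blocked because C1 carries no hydrogen.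

Step 18
Reactants: 24 4β,6α-O-isopropylidene-4α-isopropyl-1β,8-dimethyl-5α-H-hydroazul-7-en-9-one
Product: 25 7,8-epoxide of 24 (7,8-epoxy-9-ketone, epoxide face unassigned)
Conditions: H2O2, NaOH (cat.), MeOH, 0 °C
Reagents that add atoms: hydrogen peroxide, OO
Why: Weitz–Scheffer nucleophilic epoxidation should convert the α-methyl enone into the α,β-epoxy ketone, whose configuration does not matter because both epoxide carbons lose it later.

Step 19
Reactants: 25 7,8-epoxide of 24
Product: 26 4β,6α-O-isopropylidene-4α-isopropyl-1β,8-dimethyl-5α-H-hydroazul-8-en-7-ol (C7 epimers)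
Conditions: N2H4·H2O, AcOH (cat.), MeOH, 0 °C → rt
Reagents that add atoms: none
Why: In the Wharton transposition the epoxy hydrazone should lose N2 with opening of the epoxide, moving the oxygen to C7 and the double bond to C8=C9.

Step 20
Reactants: 26 4β,6α-O-isopropylidene-4α-isopropyl-1β,8-dimethyl-5α-H-hydroazul-8-en-7-ol
Product: 27 4β,6α-O-isopropylidene-4α-isopropyl-1β,8-dimethyl-5α-H-hydroazul-8-en-7-one
Conditions: Dess–Martin periodinane, CH2Cl2, rt
Reagents that add atoms: none
Why: Oxidation of the allylic alcohol should give the transposed enone with the carbonyl at C7 and the methyl on the α-carbon C8.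

Step 21
Reactants: 27 4β,6α-O-isopropylidene-4α-isopropyl-1β,8-dimethyl-5α-H-hydroazul-8-en-7-one
Product: 28 4β,6α-dihydroxy-4α-isopropyl-1β,8-dimethyl-5α-H-hydroazul-8-en-7-one
Conditions: AcOH/H2O, 40 °C
Reagents that add atoms: none
Why: Mild acid hydrolysis should remove the acetonide, and the conjugated C7 ketone is the stable α-ketol tautomer, so C6 keeps its oxygen and configuration.

Step 22
Reactants: 28 4β,6α-dihydroxy-4α-isopropyl-1β,8-dimethyl-5α-H-hydroazul-8-en-7-one; 29 4-(benzyloxy)benzoyl chloride
Product: 30 6α-[4-(benzyloxy)benzoyloxy]-4β-hydroxy-4α-isopropyl-1β,8-dimethyl-5α-H-hydroazul-8-en-7-one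
Conditions: pyridine, DMAP (cat.), CH2Cl2, 0 °C → rt
Reagents that add atoms: none
Why: Acyl transfer should esterify the only secondary hydroxyl (C6) and leave the tertiary C4 hydroxyl free, before C9 acquires a competing secondary hydroxyl.

Step 23
Reactants: 30 6α-[4-(benzyloxy)benzoyloxy]-4β-hydroxy-4α-isopropyl-1β,8-dimethyl-5α-H-hydroazul-8-en-7-one
Product: 31 6α-[4-(benzyloxy)benzoyloxy]-4β,8α,9α-trihydroxy-4α-isopropyl-1β,8β-dimethyl-5α-H-hydroazulen-7-one
Conditions: OsO4 (cat.), N-methylmorpholine N-oxide, acetone/H2O, rt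
Reagents that add atoms: N-methylmorpholine N-oxide, C[N+]1([O-])CCOCC1; water, O
Why: Syn-dihydroxylation of the enone double bond should occur from the α face, opposite the axial C1 methyl that shields the β face at C9, setting the 8α- and 9α-hydroxyls together.

Step 24
Reactants: 31 6α-[4-(benzyloxy)benzoyloxy]-4β,8α,9α-trihydroxy-4α-isopropyl-1β,8β-dimethyl-5α-H-hydroazulen-7-one
Product: 32 CNP0241001.1, (3R,3aS,4R,6S,7S,8aR)-3,6,7-trihydroxy-6,8a-dimethyl-5-oxo-3-(propan-2-yl)decahydroazulen-4-yl 4-hydroxybenzoate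
Conditions: H2 (1 atm), Pd on carbon (Pd/C), EtOAc, rt
Reagents that add atoms: none
Why: Neutral hydrogenolysis should cleave the benzyl ether only, since no alkene remains and the alkyl aryl ester is not benzylic, which avoids base at the epimerisable C6.

**Compound list**

1 | (R)-2-hydroxy-3-methylbutanoic acid | CC(C)[C@@H](O)C(=O)O | starting material
2 | pivalaldehyde (2,2-dimethylpropanal) | CC(C)(C)C=O | starting material
3 | (2R,5R)-2-tert-butyl-5-isopropyl-1,3-dioxolan-4-one (cis) | CC(C)[C@H]1O[C@@H](C(C)(C)C)OC1=O | intermediate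
4 | 4-iodo-2-methylbut-1-ene | CC(=C)CCI | starting material
5 | (2R,5R)-2-tert-butyl-5-isopropyl-5-(3-methylbut-3-en-1-yl)-1,3-dioxolan-4-one (tert-butyl cis to isopropyl) | CC(C)[C@@]1(CCC(C)=C)O[C@@H](C(C)(C)C)OC1=O | intermediate
6 | (R)-2-isopropyl-5-methylhex-5-ene-1,2-diol | CC(C)[C@@](O)(CO)CCC(C)=C | intermediate
7 | (R)-2-isopropyl-5-methyl-1,2-bis(triethylsilyloxy)hex-5-ene | CC(C)[C@@](O[Si](CC)(CC)CC)(CO[Si](CC)(CC)CC)CCC(C)=C | intermediate
8 | (R)-2-isopropyl-5-methyl-2-(triethylsilyloxy)hex-5-enal | CC(C)[C@@](O[Si](CC)(CC)CC)(C=O)CCC(C)=C | intermediate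
9 | (R)-3-isopropyl-6-methyl-3-(triethylsilyloxy)hept-6-en-1-yne | CC(C)[C@@](O[Si](CC)(CC)CC)(C#C)CCC(C)=C | intermediate
10 | 3-bromo-1,1-dimethoxypropane | COC(CCBr)OC | starting material
11 | (R)-6-isopropyl-1,1-dimethoxy-9-methyl-6-(triethylsilyloxy)dec-9-en-4-yne | CC(C)[C@@](O[Si](CC)(CC)CC)(C#CCCC(OC)OC)CCC(C)=C | intermediate
12 | (R)-6-isopropyl-9-methyl-6-(triethylsilyloxy)dec-9-en-4-ynal | CC(C)[C@@](O[Si](CC)(CC)CC)(C#CCCC=O)CCC(C)=C | intermediate
13 | 2-[(R)-2,6-dimethyl-3-(triethylsilyloxy)hept-6-en-3-yl]cyclopent-2-en-1-one | CC(C)[C@@](O[Si](CC)(CC)CC)(C1=CCCC1=O)CCC(C)=C | intermediate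
14 | 2-[(R)-2,6-dimethyl-3-(triethylsilyloxy)hept-6-en-3-yl]-3-(4,4,5,5-tetramethyl-1,3,2-dioxaborolan-2-yl)cyclopentan-1-one (ring centres unassigned) | CC(C)[C@@](O[Si](CC)(CC)CC)(C1C(B2OC(C)(C)C(C)(C)O2)CCC1=O)CCC(C)=C | intermediate
15 | 3-hydroxy-2-[(R)-2,6-dimethyl-3-(triethylsilyloxy)hept-6-en-3-yl]cyclopentan-1-one (ring centres unassigned) | CC(C)[C@@](O[Si](CC)(CC)CC)(C1C(O)CCC1=O)CCC(C)=C | intermediate
16 | 2-[(R)-2,6-dimethyl-3-(triethylsilyloxy)hept-6-en-3-yl]cyclopentane-1,3-dione (enolised) | CC(C)[C@@](O[Si](CC)(CC)CC)(C1C(=O)CCC1=O)CCC(C)=C | intermediate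
17 | 2-[(R)-2,6-dimethyl-3-(triethylsilyloxy)hept-6-en-3-yl]-3-oxocyclopent-1-en-1-yl acetate | CC(C)[C@@](O[Si](CC)(CC)CC)(C1=C(OC(C)=O)CCC1=O)CCC(C)=C | intermediate
18 | 2-[(R)-3-hydroxy-2,6-dimethylhept-6-en-3-yl]-3-oxocyclopent-1-en-1-yl acetate | CC(C)[C@@](O)(C1=C(OC(C)=O)CCC1=O)CCC(C)=C | intermediate
19 | 9-acetoxy-4β-hydroxy-4α-isopropyl-1β-methyl-5,9-cyclohydroazulen-6-one (cyclobutane C1–C5–C9–C10 on the α face) | CC(C)[C@]1(O)CC[C@]2(C)C[C@@]3(OC(C)=O)CCC(=O)[C@@]123 | intermediate
20 | trans-fused 4β-hydroxy-4α-isopropyl-1β-methylhydroazulene-6,9-dione, (3R,3aR,8aR)-3-hydroxy-8a-methyl-3-(propan-2-yl)octahydroazulene-4,7-dione | CC(C)[C@]1(O)CC[C@]2(C)CC(=O)CCC(=O)[C@H]21 | intermediate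
21 | 4β,6α-dihydroxy-4α-isopropyl-1β-methyl-5α-H-hydroazulen-9-one | CC(C)[C@]1(O)CC[C@]2(C)CC(=O)CC[C@H](O)[C@H]21 | intermediate
22 | 4β,6α-O-isopropylidene acetal of 21 | CC(C)[C@]1(OC(C)(C)O2)CC[C@]3(C)CC(=O)CC[C@H]2[C@@H]13 | intermediate
23 | 8-methyl derivative of 22 (C8 epimers) | CC(C)[C@]1(OC(C)(C)O2)CC[C@]3(C)CC(=O)C(C)C[C@H]2[C@@H]13 | intermediate
24 | 4β,6α-O-isopropylidene-4α-isopropyl-1β,8-dimethyl-5α-H-hydroazul-7-en-9-one | CC(C)[C@]1(OC(C)(C)O2)CC[C@]3(C)CC(=O)C(C)=C[C@H]2[C@@H]13 | intermediate
25 | 7,8-epoxide of 24 (epoxide face unassigned) | CC(C)[C@]1(OC(C)(C)O2)CC[C@]3(C)CC(=O)C4(C)OC4[C@H]2[C@@H]13 | intermediate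
26 | 4β,6α-O-isopropylidene-4α-isopropyl-1β,8-dimethyl-5α-H-hydroazul-8-en-7-ol (C7 epimers) | CC(C)[C@]1(OC(C)(C)O2)CC[C@]3(C)CC=C(C)C(O)[C@H]2[C@@H]13 | intermediate
27 | 4β,6α-O-isopropylidene-4α-isopropyl-1β,8-dimethyl-5α-H-hydroazul-8-en-7-one | CC(C)[C@]1(OC(C)(C)O2)CC[C@]3(C)CC=C(C)C(=O)[C@H]2[C@@H]13 | intermediate
28 | 4β,6α-dihydroxy-4α-isopropyl-1β,8-dimethyl-5α-H-hydroazul-8-en-7-one | CC(C)[C@]1(O)CC[C@]2(C)CC=C(C)C(=O)[C@H](O)[C@H]21 | intermediate
29 | 4-(benzyloxy)benzoyl chloride | O=C(Cl)c1ccc(OCc2ccccc2)cc1 | starting material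
30 | 6α-[4-(benzyloxy)benzoyloxy]-4β-hydroxy-4α-isopropyl-1β,8-dimethyl-5α-H-hydroazul-8-en-7-one | CC(C)[C@]1(O)CC[C@]2(C)CC=C(C)C(=O)[C@H](OC(=O)c3ccc(OCc4ccccc4)cc3)[C@H]21 | intermediate
31 | 6α-[4-(benzyloxy)benzoyloxy]-4β,8α,9α-trihydroxy-4α-isopropyl-1β,8β-dimethyl-5α-H-hydroazulen-7-one | CC(C)[C@]1(O)CC[C@]2(C)C[C@H](O)[C@](C)(O)C(=O)[C@H](OC(=O)c3ccc(OCc4ccccc4)cc3)[C@H]21 | intermediate
32 | CNP0241001.1, (3R,3aS,4R,6S,7S,8aR)-3,6,7-trihydroxy-6,8a-dimethyl-5-oxo-3-(propan-2-yl)decahydroazulen-4-yl 4-hydroxybenzoate | CC(C)[C@]1(O)CC[C@]2(C)C[C@H](O)[C@](C)(O)C(=O)[C@H](OC(=O)c3ccc(O)cc3)[C@H]21 | target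

**Step count and risks**

Total step count: 24. Longest linear sequence: 24 steps (1 → 32); 2, 4, 10 and 29 enter as purchased building blocks.

Steps most likely to fail:

1. Step 13 (key step). The first C–C bond may form without face discrimination if the intramolecular hydrogen bond is lost, for example after O-to-O acetyl migration in 18. Crossed addition may compete, protonation at C5 may leave the cis ring fusion, and the free tertiary aldol may open the five-membered ring by a second retro-aldol reaction during methanolysis. The fallback sets out from 17 and returns at 20; it replaces hydrogen-bond control by steric control and keeps the carbinol masked through the base treatment. Irradiation of silyl ether 17 under the same light would give the tricyclic silyloxy keto acetate F1. K2CO3 in MeOH would fragment it to the trans-fused silyloxy dione F2. HF·pyridine would then give 20. Which C1 epimer dominates under steric control would have to be determined.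

2. Step 9. Insertion into the alkyne may be slow next to the quaternary propargylic centre, and decarbonylation of the acyl rhodium hydride or engagement of the tethered alkene may take over. The fallback sets out from 12 and returns at 16 (acetylation stage of step 11); it builds the dione by acyl transfer instead of hydroacylation. Pinnick oxidation (NaClO2, NaH2PO4, 2-methylbut-2-ene) would give the alkynoic acid F3. AgNO3-catalysed 5-exo-dig cycloisomerisation would give the (Z)-enol lactone F4. NaOMe in MeOH would open the lactone to the keto ester enolate and close it by Dieckmann-type C-acylation to dione 16.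

3. Step 19. The hindered hydrazone may form slowly, and the diazene may be diverted to reduction or pyrazoline-type products instead of fragmenting. The fallback sets out from 25 and returns at 26; it replaces the ionic fragmentation by a radical one. Luche reduction (NaBH4, CeCl3·7H2O) would give the epoxy alcohol F5. 1,1'-Thiocarbonyldiimidazole would give the thiocarbonylimidazolide F6. Bu3SnH with AIBN would generate the C9 radical, which opens the adjacent epoxide (Barton–McCombie-type deoxygenation with epoxide fragmentation) to give the allylic alcohol 26.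

**Further compounds**

F1 | step 13 | 9-acetoxy-4α-isopropyl-1β-methyl-4β-(triethylsilyloxy)-5,9-cyclohydroazulen-6-one | CC(C)[C@]1(O[Si](CC)(CC)CC)CC[C@]2(C)C[C@@]3(OC(C)=O)CCC(=O)[C@@]123
F2 | step 13 | trans-fused 4α-isopropyl-1β-methyl-4β-(triethylsilyloxy)hydroazulene-6,9-dione | CC(C)[C@]1(O[Si](CC)(CC)CC)CC[C@]2(C)CC(=O)CCC(=O)[C@H]21
F3 | step 9 | (R)-6-isopropyl-9-methyl-6-(triethylsilyloxy)dec-9-en-4-ynoic acid | CC(C)[C@@](O[Si](CC)(CC)CC)(C#CCCC(=O)O)CCC(C)=C
F4 | step 9 | (Z)-5-[(R)-2-isopropyl-5-methyl-2-(triethylsilyloxy)hex-5-en-1-ylidene]dihydrofuran-2(3H)-one | CC(C)[C@@](O[Si](CC)(CC)CC)(/C=C1/CCC(=O)O1)CCC(C)=C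
F5 | step 19 | 7,8-epoxy-4β,6α-O-isopropylidene-4α-isopropyl-1β,8-dimethyl-5α-H-hydroazulen-9-ol (C9 epimers) | CC(C)[C@]1(OC(C)(C)O2)CC[C@]3(C)CC(O)C4(C)OC4[C@H]2[C@@H]13
F6 | step 19 | O-(1H-imidazol-1-ylcarbonothioyl) derivative of F5 at C9 | CC(C)[C@]1(OC(C)(C)O2)CC[C@]3(C)CC(OC(=S)n4ccnc4)C5(C)OC5[C@H]2[C@@H]13
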